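(The constants were chosen freely.)

We want to know which of the four flasks, alike but for temperature, holds the most product after the given time.

all flasks: substrate 0.10 M; partner 0.500 equiv; catalyst 0.5 mol%; time 12 h
- Monday's: temperature 45 °C
- Friday's: temperature 25 °C
- Wednesday's: temperature 65 °C
- Tuesday's: temperature 85 °C

    partner → decomposed reagent (k1 = 0.059 /h, Ea1 = 107 kJ/mol)
    substrate + partner + catalyst ⇌ product + catalyst, rate k2*[substrate]*[partner]*[catalyst] forward; the back reaction follows from the equilibrium constant (K2 = 330 /M, k2 = 920 /M²/h, Ea2 = 49.0 kJ/mol, ΔH2 = −42.0 kJ/mol)
    (constants at 25 °C)

- at 25 °C the constants are as listed, elsewhere as the activation energies and enthalpies make them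

* the flask with the highest amount of product, in percent of the substrate charged ("all alike" if they lie within 1.5 percentage points) (Monday's / Friday's / Wednesday's / Tuesday's / all alike)
* final product, as a percentage of the substrate charged, in Monday's
* final product, as a percentage of the substrate charged, in Friday's
* final product, as a percentage of the substrate charged, in Wednesday's
* final product, as a percentage of the substrate charged, in Tuesday's

We turn the question round and ask what the numbers would have to say for a warmer flask to beat Friday's. Partner has two exits: it decays by itself, or it couples with substrate on the catalyst. While substrate stays near its charge, coupling is a pseudo-first-order loss of partner with the constant k·c(substrate)·c(catalyst), which at 25 °C is 0.0460 /h. Decay constant over coupling constant is then 1.28 in Friday's, and this number, the waste ratio (the usual selectivity factor, inverted), is what we carry. With 0.500 equiv of partner, product cannot pass a ceiling of 21.9% of the substrate, leaving aside the back reaction. Both exits together give Friday's 1.26 partner lifetimes in 12 h, so we reckon 15.7% for Friday's.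

A warmer flask, even with its partner used to the last, beats that figure only with a waste ratio under 2.19, a rise of 1.70 times on Friday's. But the ratio climbs on warming, since decay's activation energy stands 58.0 kJ/mol above coupling's: from 25 °C to 85 °C decay speeds up 1400 times and coupling 27 times, so the ratio rises 50.4 times, to 64.6 in Tuesday's, whose ceiling is 0.762%. Monday's lies a third of the way up in degrees, and taking the cube root of that rise, an estimate and no bound, gives Monday's a ratio of roughly 4.74 and a rough ceiling of 8.72%, lower than our Friday figure. So we commit to Friday's.

The forecast named Friday's, with 14.7% there, 6.5% in Monday's, 0.69% in Wednesday's and <0.001% in Tuesday's, on the ground that “warming sends more of it to waste than to product”. The simulation puts Friday's on top with 14.6%, against 6.43% in Monday's, 0.684% in Wednesday's and 0% in Tuesday's, and our figure for Friday's stands 1.1 percentage points above it.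

At 12.0 h in Friday's, decay uses partner 1.5 times as fast as forward coupling, which is the waste ratio divided by the 85.4% of substrate still there, 1.50, and after 120 h the product in Friday's reads 18.6%, less than the ceiling of 21.9%. In Monday's, the product reads 6.90% at 6.00 h, lower than its rough ceiling of 8.72%, and with partner down to 0.176% of its charge it stands at 6.43% at 12.0 h.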